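C1 = prenyl-bearing quaternary carbon, C2/C5 = ketone carbons, C3=C4 = enedione alkene, C6 = aryl-bearing quaternary carbon, C7=C8(CH3)–C9 = three-carbon bridge, C10 = benzylic CH, C11–C16 = arene (C11 on C10, C16 on C6); ring A = C1–C6, ring B = C1/C6/C16/C11/C10, ring C = C6–C7–C8–C9–C10–C1, ring D = arene.
Cuts, backwards: both aryl O–H from O–CH3; C3=C4 from a saturated dione; C8–C9 (ring C) by B-alkyl Suzuki coupling; C6–C7 by a formaldehyde aldol; C10=C9 by methylenation; last, C1–C2 and C5–C6 together.
Enabling feature: ring A carries its carbonyls at C2 and C5, 1,4 across C3=C4, and shares C1–C6 with five-membered ring B, whose third sp3 carbon C10 is benzylic. With a carbonyl on C10, C1–C6 is the enone bond of a 2-prenylindenone and C2–C3=C4–C5 is what a 1,4-dioxygenated butadiene delivers in a [4+2] addition.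
Forward: rings B and D come with the indanone; ring A closes in the cycloaddition; C9 is added to C10 and C7/C8 to C6; ring C closes last; then the enedione and the free hydroquinone are unveiled.
Stereochemistry: C1 and C6 (cis) come from the catalyst-controlled cycloaddition; the cis fusion is kept when C6 becomes quaternary; C10 comes from hydroboration on the face away from the C1 and C6 top-face substituents, proof-read by a ring closure open only to that epimer.
Key step: step 5

Assumption: one enantiomer of the oxazaborolidinium ion is taken to expose the C1=C6 face that gives 10 as drawn; which one is to be established on the first run.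

Step 1
Reactants: 1 4,7-dimethoxyindan-1-one
Product: 3 4,7-dimethoxy-1H-inden-1-one, via 3-bromo-4,7-dimethoxyindan-1-one 2 (not isolated)
Conditions: NBS, AIBN (cat.), PhCF3, 80 °C; then Et3N, 0 °C
Reagents that add atoms: none
Why: Wohl–Ziegler bromination takes the benzylic C3–H and the β-bromo ketone loses HBr by E1cB elimination with the amine, the standard entry to indenones; the crude indenone is used at once to avoid dimerisation.

Step 2
Reactants: 3 4,7-dimethoxy-1H-inden-1-one
Product: 4 2-iodo-4,7-dimethoxy-1H-inden-1-one
Conditions: I2, pyridine, CH2Cl2, 0 °C to rt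
Reagents that add atoms: iodine, [I][I]
Why: α-Iodination of a cyclic enone by conjugate addition of pyridine, iodination of the enolate and loss of pyridine (addition–elimination) places the halogen only on the α-carbon.

Step 3
Reactants: 4 2-iodo-4,7-dimethoxy-1H-inden-1-one; 5 tributyl(3-methylbut-2-en-1-yl)stannane
Product: 6 4,7-dimethoxy-2-(3-methylbut-2-en-1-yl)-1H-inden-1-one
Conditions: Pd2(dba)3 (cat.), AsPh3, CuI (cat.), NMP, rt
Reagents that add atoms: none
Why: Stille cross-coupling of an α-iodo enone with an allylic stannane joins the unsubstituted allyl terminus to the α-carbon and, unlike a dehydrogenation of 2-prenylindanone, leaves no choice between endocyclic and exocyclic unsaturation.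

Step 4
Reactants: 7 (1E,3E)-buta-1,3-diene-1,4-diyl diacetate
Product: 9 (1E,3E)-1,4-bis(tert-butyldimethylsilyloxy)buta-1,3-diene, via dilithium (1E,3E)-buta-1,3-diene-1,4-diolate 8 (not isolated)
Conditions: MeLi (4.2 equiv), THF, −78 to 0 °C; TBSCl (excess), DMPU, −78 °C to rt
Reagents that add atoms: tert-butyldimethylsilyl chloride, CC(C)(C)[Si](C)(C)Cl
Why: Cleavage of enol acetates by methyllithium gives the lithium enolates with retention of double-bond geometry, and O-silylation then fixes the (E,E)-diene, the only isomer with an accessible s-cis conformation for the Diels–Alder step.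

Step 5
Reactants: 6 4,7-dimethoxy-2-(3-methylbut-2-en-1-yl)-1H-inden-1-one; 9 (1E,3E)-1,4-bis(tert-butyldimethylsilyloxy)buta-1,3-diene
Product: 10 endo cycloadduct (cis-fused tetrahydrofluorenone; silyloxy groups on C2 and C5; C3=C4; C10 ketone)
Conditions: B-(o-tolyl)oxazaborolidine from α,α-diphenylprolinol (20 mol %, of the handedness required for 10), Tf2NH (18 mol %), 9 (2 equiv), CH2Cl2, −78 to −40 °C
Reagents that add atoms: none
Why: The boron cation binds the C10 carbonyl of the strained, s-trans-locked indenone and lowers its LUMO, so the electron-rich (E,E)-diene adds across C1=C6 in a concerted, asynchronous [4+2] cycloaddition that bonds first at the β-carbon C6. The closest known reaction type is the oxazaborolidinium-catalysed Diels–Alder reaction of cyclic enones and quinones with silyloxy dienes. Ring A closes in one [4+2] event, suprafacial on both partners, forming C1–C2 and C5–C6 and leaving C3=C4 in place. C1 and C6 are cis because both bonds form on one face of the ring alkene, their absolute sense comes from the catalyst's aryl groups blocking the other face, and the C2/C5 configurations follow from the E,E geometry of 9 and the endo transition state (they are erased later). The step needs π-facial selectivity, supplied by the catalyst, and chemoselectivity for C1=C6 over the prenyl alkene, secured because only the conjugated, strained indenone bond is activated; regiochemistry does not arise because 9 is C2-symmetric.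

Step 6
Reactants: 10 endo cycloadduct
Product: 11 C10-methylene bis-silyl ether (C10=C9H2)
Conditions: Ph3PCH3Br, KOtBu, toluene, 90 °C
Reagents that add atoms: methyltriphenylphosphonium bromide, C[P+](c1ccccc1)(c1ccccc1)c1ccccc1.[Br-]
Why: Wittig methylenation; the C10 ketone has no α-hydrogen (C1 quaternary, aryl on the other side), so the ylide can only add to the carbonyl and no stereocentre is touched.

Step 7
Reactants: 11 C10-methylene bis-silyl ether
Product: 12 C2,C5-diol
Conditions: Bu4NF, THF, 0 to 40 °C
Reagents that add atoms: none
Why: Fluoride-induced Si–O cleavage frees both allylic alcohols under non-acidic conditions that spare the electron-rich exocyclic styrene and the prenyl group.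

Step 8
Reactants: 12 C2,C5-diol
Product: 13 cis-fused ene-1,4-dione (C2 and C5 ketones; C3=C4; C6–H)
Conditions: Dess–Martin periodinane, NaHCO3, CH2Cl2, 0 °C to rt
Reagents that add atoms: none
Why: Dess–Martin oxidation converts both secondary allylic alcohols into ketones; with C1 quaternary the enedione cannot aromatise, and the C2/C5 stereocentres, no longer needed, disappear.

Step 9
Reactants: 13 cis-fused ene-1,4-dione
Product: 14 cis-fused saturated 1,4-dione
Conditions: Zn dust, AcOH, rt
Reagents that add atoms: none
Why: Zinc in acetic acid reduces only the doubly activated C3=C4 bond of an ene-1,4-dione (dissolving-metal conjugate reduction), removing the Michael acceptor that would not survive the ylide and borane used later, while C6–H stays in the more stable cis-fused arrangement.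

Step 10
Reactants: 14 cis-fused saturated 1,4-dione
Product: 15 C6-hydroxymethyl dione (CH2OH cis to prenyl)
Conditions: 37% aq. CH2O, K2CO3 (cat.), THF, 0 °C to rt
Reagents that add atoms: formaldehyde, C=O
Why: Aldol addition to formaldehyde under mild, reversible base occurs at C6, the only position both α to a ketone and benzylic and so by far the most acidic, and the adduct that accumulates is the cis-fused one with C7 on the prenyl face, which sets the C6 quaternary centre.

Step 11
Reactants: 15 C6-hydroxymethyl dione
Product: 16 C6-formyl dione
Conditions: Dess–Martin periodinane, NaHCO3, CH2Cl2, 0 °C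
Reagents that add atoms: none
Why: Dess–Martin oxidation of the neopentyl primary alcohol under buffered, non-nucleophilic conditions gives the non-enolisable β-keto aldehyde, which is carried on without storage to forestall deformylation.

Step 12
Reactants: 16 C6-formyl dione
Product: 17 C6-[(Z)-2-iodoprop-1-enyl] dione (iodine cis to C6)
Conditions: EtPPh3I, n-BuLi, THF; I2, −78 °C; NaN(SiMe3)2, −20 °C; then 16, −78 to −20 °C
Reagents that add atoms: ethyltriphenylphosphonium iodide, CC[P+](c1ccccc1)(c1ccccc1)c1ccccc1.[I-]; iodine, [I][I]
Why: Stork–Zhao-type Wittig olefination with the α-iodo ylide Ph3P=C(I)CH3 reacts with the aldehyde much faster than with the two hindered ketones and, through the kinetically favoured cis-oxaphosphetane, gives the iodoalkene with iodine cis to C6, the geometry the ring closure needs.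

Step 13
Reactants: 17 C6-[(Z)-2-iodoprop-1-enyl] dione
Product: 19 ring C-closed dimethyl ether with saturated ring A, via C9-boryl 9-BBN adduct 18 (not isolated)
Conditions: 9-BBN, THF, 0 °C to rt; then Pd(dppf)Cl2 (cat.), AsPh3, Cs2CO3, DMF/H2O, rt to 50 °C
Reagents that add atoms: none
Why: 9-BBN hydroborates the 1,1-disubstituted C10=C9 alkene at its CH2 terminus far faster than the trisubstituted alkenes, delivering hydrogen to C10 from the ring A face (the other face carries the prenyl and iodoalkenyl groups), and intramolecular B-alkyl Suzuki–Miyaura coupling (oxidative addition of zerovalent palladium into C–I with retention, transmetalation, reductive elimination) then forms C8–C9 and closes ring C, a closure geometrically possible only for the C10 epimer with C9 on the bridge face.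

Step 14
Reactants: 19 ring C-closed dimethyl ether with saturated ring A
Product: 20 target dimethyl ether (ene-1,4-dione restored)
Conditions: 2-iodoxybenzoic acid (IBX), DMSO/toluene, 70 °C
Reagents that add atoms: none
Why: IBX-mediated dehydrogenation of a ketone to its enone; C3 and C4 are the only enolisable positions (C1 and C6 are quaternary), so a single ene-1,4-dione forms and cannot be oxidised further.

Step 15
Reactants: 20 target dimethyl ether
Product: 22 CNP0513322.1, via ring D quinone 21 (not isolated)
Conditions: (NH4)2Ce(NO3)6, MeCN/H2O, 0 °C; then Na2S2O4, EtOAc/H2O, rt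
Reagents that add atoms: water, O
Why: Oxidative demethylation of a 1,4-dimethoxyarene with (NH4)2Ce(NO3)6 gives the para-quinone at 0 °C without touching the alkenes, and dithionite then reduces the quinone, a far better electron acceptor than the ene-dione, to the hydroquinone.

Compound list
1 | 4,7-dimethoxyindan-1-one | COc1ccc(OC)c2C(=O)CCc12 | starting material
2 | 3-bromo-4,7-dimethoxyindan-1-one (racemic) | COc1ccc(OC)c2C(=O)CC(Br)c12 | intermediate (not isolated)
3 | 4,7-dimethoxy-1H-inden-1-one | COc1ccc(OC)c2C(=O)C=Cc12 | intermediate
4 | 2-iodo-4,7-dimethoxy-1H-inden-1-one | COc1ccc(OC)c2C(=O)C(I)=Cc12 | intermediate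
5 | tributyl(3-methylbut-2-en-1-yl)stannane | CC(C)=CC[Sn](CCCC)(CCCC)CCCC | starting material
6 | 4,7-dimethoxy-2-(3-methylbut-2-en-1-yl)-1H-inden-1-one | CC(C)=CCC1=Cc2c(OC)ccc(OC)c2C1=O | intermediate
7 | (1E,3E)-buta-1,3-diene-1,4-diyl diacetate | CC(=O)O/C=C/C=C/OC(C)=O | starting material
8 | dilithium (1E,3E)-buta-1,3-diene-1,4-diolate | [Li]O/C=C/C=C/O[Li] | intermediate (not isolated)
9 | (1E,3E)-1,4-bis(tert-butyldimethylsilyloxy)buta-1,3-diene | CC(C)(C)[Si](C)(C)O/C=C/C=C/O[Si](C)(C)C(C)(C)C | intermediate
10 | endo cycloadduct: cis-fused 1,4-bis(tert-butyldimethylsilyloxy)-5,8-dimethoxy-9a-(3-methylbut-2-en-1-yl)-1,4,4a,9a-tetrahydro-9H-fluoren-9-one; H on C6 cis to prenyl, both silyloxy groups on the opposite face of ring A | CC(C)=CC[C@]12C(=O)c3c(OC)ccc(OC)c3[C@H]1[C@@H](O[Si](C)(C)C(C)(C)C)C=C[C@H]2O[Si](C)(C)C(C)(C)C | intermediate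
11 | 9-methylene analogue of 10 (C10=C9H2 in place of the C10 ketone) | CC(C)=CC[C@]12C(=C)c3c(OC)ccc(OC)c3[C@H]1[C@@H](O[Si](C)(C)C(C)(C)C)C=C[C@H]2O[Si](C)(C)C(C)(C)C | intermediate
12 | C2,C5-diol from 11 (both hydroxyls trans to prenyl) | CC(C)=CC[C@]12C(=C)c3c(OC)ccc(OC)c3[C@H]1[C@@H](O)C=C[C@H]2O | intermediate
13 | cis-fused 5,8-dimethoxy-9-methylene-9a-prenyl-4a,9a-dihydro-1H-fluorene-1,4(9H)-dione (ene-1,4-dione) | CC(C)=CC[C@]12C(=C)c3c(OC)ccc(OC)c3[C@H]1C(=O)C=CC2=O | intermediate
14 | cis-fused 5,8-dimethoxy-9-methylene-9a-prenyl-2,3,4a,9a-tetrahydro-1H-fluorene-1,4(9H)-dione | CC(C)=CC[C@]12C(=C)c3c(OC)ccc(OC)c3[C@H]1C(=O)CCC2=O | intermediate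
15 | 4a-(hydroxymethyl) derivative of 14 (CH2OH on C6, cis to prenyl) | CC(C)=CC[C@]12C(=C)c3c(OC)ccc(OC)c3[C@@]1(CO)C(=O)CCC2=O | intermediate
16 | 4a-formyl derivative of 14 (CHO on C6, cis to prenyl) | CC(C)=CC[C@]12C(=C)c3c(OC)ccc(OC)c3[C@@]1(C=O)C(=O)CCC2=O | intermediate
17 | 4a-[(Z)-2-iodoprop-1-en-1-yl] derivative of 14 (C7H=C8(CH3)I on C6, iodine cis to C6) | CC(C)=CC[C@]12C(=C)c3c(OC)ccc(OC)c3[C@@]1(/C=C(/C)I)C(=O)CCC2=O | intermediate
18 | hydroboration adduct of 17: C10–H on the ring A face, C9H2–B(9-borabicyclo[3.3.1]nonyl) cis to prenyl | CC(C)=CC[C@]12[C@H](CB4C5CCCC4CCC5)c3c(OC)ccc(OC)c3[C@@]1(/C=C(/C)I)C(=O)CCC2=O | intermediate (not isolated)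
19 | 3,4-dihydro target dimethyl ether (rings A–D complete; ring A saturated 1,4-dione; prenyl syn to the C7=C8–C9 bridge) | CC(C)=CC[C@@]12C(=O)CCC(=O)[C@@]13C=C(C)C[C@@H]2c1c(OC)ccc(OC)c13 | intermediate
20 | target O,O-dimethyl ether (ene-1,4-dione in ring A) | CC(C)=CC[C@@]12C(=O)C=CC(=O)[C@@]13C=C(C)C[C@@H]2c1c(OC)ccc(OC)c13 | intermediate
21 | ring D para-quinone of the target | CC(C)=CC[C@@]12C(=O)C=CC(=O)[C@@]13C=C(C)C[C@@H]2C1=C3C(=O)C=CC1=O | intermediate (not isolated)
22 | CNP0513322.1 (hydroquinone ring D, enedione ring A, prenyl on C1 syn to the C7=C8–C9 bridge) | CC(C)=CC[C@@]12C(=O)C=CC(=O)[C@@]13C=C(C)C[C@@H]2c1c(O)ccc(O)c13 | target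

Total step count: 15. Longest linear sequence: 14 steps (steps 1–3 and 5–15; step 4 is the one-step branch to the diene).

Steps most likely to fail

Step 13. Hydroboration may deliver hydrogen to the top face of the exocyclic alkene, giving the C10 epimer that cannot cyclise. The borane may also reduce the two ketones before it reaches the hindered alkene, or the strained intramolecular transmetalation may stall so that protodeboronation wins. The fallback sets out from 17 and uses a tin hydride-mediated vinyl radical cyclisation (Bu3SnH added slowly, AIBN, benzene, 80 °C, or Et3B/air at low temperature). The C8 radical should add 6-endo to the CH2 terminus C9, since the 5-exo mode would build a benzonorbornadiene. The bridgehead C10 radical can take hydrogen only from the exo side, so C10 is set by the ring closure itself. The fallback comes back to the route at 19 and forms no further compound (F0).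

Step 5. Enantiofacial discrimination may be poor, because the α-prenyl group removes the α-C–H contact that usually orients this catalyst and the peri methoxy group competes for boron. The acidic catalyst may also destroy the silyl dienol ether before cycloaddition. The fallback sets out from 6 and 9 and runs the cycloaddition thermally without catalyst (toluene, 90 °C, BHT). The endo adduct then forms as a racemate, that is 10 together with its mirror image ent-10 F1. The enantiomers are separated by preparative chromatography on a chiral stationary phase, and the route is rejoined at 10.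

Step 12. Olefination of the neopentyl, non-enolisable β-keto aldehyde may be slow or poorly Z-selective. The basic ylide may remove the formyl group by retro-Claisen attack, or the aldehyde may undergo an intramolecular carbonyl-ene reaction with the neighbouring prenyl group. The fallback sets out from 16 with a non-basic dibromo-olefination (CBr4, PPh3, CH2Cl2, 0 °C) to the 1,1-dibromoalkene F2. A trans-selective Negishi monomethylation (MeZnCl, Pd(DPEphos)Cl2 cat., THF, 0 °C) then replaces the bromine trans to C6 and leaves the (Z)-bromoalkene F3. F3 is hydroborated to the B-alkyl-9-BBN adduct F4 and cyclised under the conditions of step 13, so the route is rejoined at 19.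

Further compounds
F0 | step 13 | none | none
F1 | step 5 | ent-10, mirror image of the endo cycloadduct | CC(C)=CC[C@@]12C(=O)c3c(OC)ccc(OC)c3[C@@H]1[C@H](O[Si](C)(C)C(C)(C)C)C=C[C@@H]2O[Si](C)(C)C(C)(C)C
F2 | step 12 | 4a-(2,2-dibromoethenyl) derivative of 14 | CC(C)=CC[C@]12C(=C)c3c(OC)ccc(OC)c3[C@@]1(C=C(Br)Br)C(=O)CCC2=O
F3 | step 12 | 4a-[(Z)-2-bromoprop-1-en-1-yl] derivative of 14 (bromine cis to C6) | CC(C)=CC[C@]12C(=C)c3c(OC)ccc(OC)c3[C@@]1(/C=C(/C)Br)C(=O)CCC2=O
F4 | step 12 | hydroboration adduct of F3 (C9H2–B(9-borabicyclo[3.3.1]nonyl), C10–H on the ring A face) | CC(C)=CC[C@]12[C@H](CB4C5CCCC4CCC5)c3c(OC)ccc(OC)c3[C@@]1(/C=C(/C)Br)C(=O)CCC2=O
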